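**Plan**
Rings are lettered A to E from the 2,4,6-trihydroxyphenoxy end; the retrosynthesis first removes ten O-methyl groups and a carboxyl group placed temporarily on ring D.
Ring D is then cut at two C–C bonds. Numbering it from the carbon bonded to the ring C oxygen (C1), the adjacent C3(OH)–C4(O–ring E)–C5(OH) triad is C1–C3 of a 2-aryloxycyclohexane-1,3-dione. C6 is the fourth sp2 carbon of its bis(silyl) dienol ether, and C1–C2 are the alkyne carbons of a 3-aryloxypropiolate; bonds C6–C1 and C2–C3 are cut, and the dione's two CH2 groups return as ethylene.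
The D–E ether goes back to O–H insertion of 2-diazocyclohexane-1,3-dione into 3,4,5-trimethoxyphenol. The A–B and B–C ethers go back to two Cu-catalysed couplings with a benzyl-protected 4-bromo-2,6-dimethoxyphenol, and the O–C≡C unit to trichloroethylene.
Forward: rings A, B, C and E are bought as methyl ethers; the A–B–C phenol (steps 1–5) becomes the ynoate (steps 6–7), the diene is made in steps 8–10, ring D is built last (step 11), then decarboxylation and demethylation (steps 12–13).
Stereochemistry: the target is achiral with no stereocentre; only the regiochemistry of ring D formation matters, and the polarisation of the diene sets it.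

Key step: step 11

Remark: 17 is written as its enol tautomer, bicycle 20 is a racemate whose bridgehead centres vanish on aromatisation, and 4-bromo-2,6-dimethoxyphenol (1) is taken as a purchased material.

**Route**

Step 1
Reactants: 1 4-bromo-2,6-dimethoxyphenol
Product: 2 2-(benzyloxy)-5-bromo-1,3-dimethoxybenzene
Conditions: BnBr, K2CO3, DMF, rt
Reagents that add atoms: benzyl bromide, BrCc1ccccc1
Why: Williamson ether synthesis, the phenoxide displacing bromide by SN2, masks the hindered phenol as an ether that survives copper catalysis and is later removed by hydrogenolysis.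

Step 2
Reactants: 3 2,4,6-trimethoxyphenol; 2 2-(benzyloxy)-5-bromo-1,3-dimethoxybenzene
Product: 4 2-(benzyloxy)-1,3-dimethoxy-5-(2,4,6-trimethoxyphenoxy)benzene
Conditions: CuI (10 mol%), picolinic acid (20 mol%), K3PO4, DMSO, 90 °C, Ar
Reagents that add atoms: none
Why: Ullmann-type copper-catalysed C–O coupling with a picolinate ligand is established for di-ortho-substituted phenols and electron-rich aryl bromides, and the bromide of 2 has two free ortho positions.

Step 3
Reactants: 4 2-(benzyloxy)-1,3-dimethoxy-5-(2,4,6-trimethoxyphenoxy)benzene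
Product: 5 2,6-dimethoxy-4-(2,4,6-trimethoxyphenoxy)phenol
Conditions: H2 (1 atm), 10% Pd/C, EtOAc–EtOH, rt
Reagents that add atoms: none
Why: Catalytic hydrogenolysis cleaves only the benzylic C–O bond and leaves methyl and diaryl ethers untouched.

Step 4
Reactants: 5 2,6-dimethoxy-4-(2,4,6-trimethoxyphenoxy)phenol; 2 2-(benzyloxy)-5-bromo-1,3-dimethoxybenzene
Product: 6 2-(benzyloxy)-5-[2,6-dimethoxy-4-(2,4,6-trimethoxyphenoxy)phenoxy]-1,3-dimethoxybenzene
Conditions: CuI (10 mol%), picolinic acid (20 mol%), K3PO4, DMSO, 90 °C, Ar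
Reagents that add atoms: none
Why: A second Ullmann-type coupling under the same conditions should work because phenol 5 has the same 2,6-dimethoxy environment as 3.

Step 5
Reactants: 6 2-(benzyloxy)-5-[2,6-dimethoxy-4-(2,4,6-trimethoxyphenoxy)phenoxy]-1,3-dimethoxybenzene
Product: 7 4-[2,6-dimethoxy-4-(2,4,6-trimethoxyphenoxy)phenoxy]-2,6-dimethoxyphenol
Conditions: H2 (1 atm), 10% Pd/C, EtOAc–EtOH, rt
Reagents that add atoms: none
Why: Benzyl ether hydrogenolysis as in step 3 frees the ring C phenol that will carry the alkyne.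

Step 6
Reactants: 7 4-[2,6-dimethoxy-4-(2,4,6-trimethoxyphenoxy)phenoxy]-2,6-dimethoxyphenol; 8 trichloroethylene
Product: 10 2-{[(E)-1,2-dichloroethenyl]oxy}-5-[2,6-dimethoxy-4-(2,4,6-trimethoxyphenoxy)phenoxy]-1,3-dimethoxybenzene, via dichloroacetylene 9 (not isolated)
Conditions: 8 (2 equiv), K2CO3, DMF, 70 °C
Reagents that add atoms: none
Why: Base-induced dehydrochlorination of 8 gives 9 in situ and anti addition of the phenol across it gives the E-configured dichlorovinyl ether, the established trichloroethylene entry to ynol ether precursors.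

Step 7
Reactants: 10 2-{[(E)-1,2-dichloroethenyl]oxy}-5-[2,6-dimethoxy-4-(2,4,6-trimethoxyphenoxy)phenoxy]-1,3-dimethoxybenzene
Product: 13 benzyl 3-{4-[2,6-dimethoxy-4-(2,4,6-trimethoxyphenoxy)phenoxy]-2,6-dimethoxyphenoxy}prop-2-ynoate, via chloroethynyl ether 11 (not isolated), via lithium aryloxyacetylide 12 (not isolated)
Conditions: n-BuLi (2.1 equiv), THF, −78 to −40 °C; then BnOCOCl (1.5 equiv), −78 to 0 °C
Reagents that add atoms: benzyl chloroformate, O=C(Cl)OCc1ccccc1
Why: Vinylic deprotonation with loss of LiCl gives 11, chlorine–lithium exchange with the second equivalent of n-BuLi gives 12, and C-acylation of this acetylide by the chloroformate gives the ynoate (haloenol ether elimination followed by acetylide acylation), the two ortho methoxy groups shielding the ynol ether oxygen.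

Step 8
Reactants: 14 cyclohexane-1,3-dione
Product: 15 2-diazocyclohexane-1,3-dione
Conditions: 4-acetamidobenzenesulfonyl azide, Et3N, MeCN, 0 °C to rt
Reagents that add atoms: 4-acetamidobenzenesulfonyl azide, CC(=O)Nc1ccc(cc1)S(=O)(=O)N=[N+]=[N-]
Why: Regitz diazo transfer onto the acidic C2 of a 1,3-dione is a standard, high-yielding reaction.

Step 9
Reactants: 15 2-diazocyclohexane-1,3-dione; 16 3,4,5-trimethoxyphenol
Product: 17 3-hydroxy-2-(3,4,5-trimethoxyphenoxy)cyclohex-2-en-1-one (enol form of 2-(3,4,5-trimethoxyphenoxy)cyclohexane-1,3-dione)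
Conditions: Rh2(OAc)4 (2 mol%), 16 (1.5 equiv), PhCF3, 80 °C, slow addition of 15
Reagents that add atoms: none
Why: Rh2(OAc)4-catalysed O–H insertion of a 2-diazo-1,3-dicarbonyl compound into a phenol is a known carbenoid reaction, and slow addition of 15 to excess phenol in an electron-poor solvent should suppress diazo dimerisation and attack on ring carbons.

Step 10
Reactants: 17 3-hydroxy-2-(3,4,5-trimethoxyphenoxy)cyclohex-2-en-1-one
Product: 19 2-(3,4,5-trimethoxyphenoxy)-1,3-bis(trimethylsilyloxy)cyclohexa-1,3-diene, via silyloxy enone 18 (not isolated)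
Conditions: TMSCl, Et3N, THF, 0 °C to rt, filter and concentrate under Ar; then LiN(iPr)2, THF, −78 °C, TMSCl, −78 °C to rt; pentane, filtration, no aqueous work-up
Reagents that add atoms: chlorotrimethylsilane, C[Si](C)(C)Cl
Why: O-silylation of the enol gives 18 and O-silylation of its lithium enolate gives the diene (the standard two-stage preparation of 1,3-bis(trimethylsilyloxy)cyclohexa-1,3-dienes), and because both oxygens end up silylated, α′- and γ-deprotonation of 18 lead to the same compound.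

Step 11
Reactants: 19 2-(3,4,5-trimethoxyphenoxy)-1,3-bis(trimethylsilyloxy)cyclohexa-1,3-diene; 13 benzyl 3-{4-[2,6-dimethoxy-4-(2,4,6-trimethoxyphenoxy)phenoxy]-2,6-dimethoxyphenoxy}prop-2-ynoate
Product: 22 benzyl 6-{4-[2,6-dimethoxy-4-(2,4,6-trimethoxyphenoxy)phenoxy]-2,6-dimethoxyphenoxy}-2,4-dihydroxy-3-(3,4,5-trimethoxyphenoxy)benzoate, via bicyclo[2.2.2]octadiene adduct 20 (not isolated), via bis(trimethylsilyl) ether 21 (not isolated)
Conditions: 19 (3 equiv), neat with a little mesitylene, sealed tube, Ar, 150–160 °C; then 1 M HCl, THF, rt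
Reagents that add atoms: none
Why: Proposed new method: the electron-rich diene 19 should add in a thermal, concerted but asynchronous [4+2] cycloaddition across the ester-conjugated triple bond of 13 to give bicyclo[2.2.2]octa-2,5-diene 20, which at the same temperature loses its saturated CH2–CH2 bridge as ethylene in a retro-[4+2] driven by aromatisation and gas evolution to give 21, and dilute acid then cleaves the two aryl silyl ethers. The closest known reaction type is the Alder–Rickert synthesis of 2,4-dihydroxybenzoates from 1,3-bis(trimethylsilyloxy)cyclohexa-1,3-dienes and acetylenic esters such as 2-butynoates, which places the ynoate β-substituent at C6 of the benzoate; a β-aryloxy ynoate has not been used in this role, and although the oxygen donor raises the LUMO, its inductive pull and the ester should keep the β-carbon the electrophilic site. Ring D is closed by intermolecular cycloaddition that forms two C–C bonds (diene CH terminus to the aryloxy-bearing alkyne carbon, silyloxy-bearing terminus to the ester-bearing carbon), and the six-membered ring so formed is the one that remains after ethylene loss. The two bridgehead stereocentres of 20 are fixed relative to each other by the bicycle, arise as a racemate and are erased on aromatisation, so no stereocontrol is required. The only selectivity needed is regiochemical: the CH terminus of 19 carries the largest HOMO coefficient (β to one silyloxy group, vinylogously δ to the other) and bonds to the β-carbon of 13, which places the ring C oxygen para to the ring E oxygen and the ester ortho to a hydroxyl where it can be removed; excess diene and acid-free, oxygen-free heating guard against premature desilylation of 19.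

Step 12
Reactants: 22 benzyl 6-{4-[2,6-dimethoxy-4-(2,4,6-trimethoxyphenoxy)phenoxy]-2,6-dimethoxyphenoxy}-2,4-dihydroxy-3-(3,4,5-trimethoxyphenoxy)benzoate
Product: 24 5-{4-[2,6-dimethoxy-4-(2,4,6-trimethoxyphenoxy)phenoxy]-2,6-dimethoxyphenoxy}-2-(3,4,5-trimethoxyphenoxy)benzene-1,3-diol, via carboxylic acid 23 (not isolated)
Conditions: H2 (1 atm), 10% Pd/C, EtOAc, rt; filter; then DMSO, 110 °C, Ar
Reagents that add atoms: none
Why: Hydrogenolysis frees the acid under neutral conditions, and this benzoic acid with oxygen on both ortho carbons and the para carbon (phloroglucinol-carboxylic acid type) should lose CO2 on mild heating by ipso-protonation (thermal protodecarboxylation).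

Step 13
Reactants: 24 5-{4-[2,6-dimethoxy-4-(2,4,6-trimethoxyphenoxy)phenoxy]-2,6-dimethoxyphenoxy}-2-(3,4,5-trimethoxyphenoxy)benzene-1,3-diol
Product: 25 5-{4-[4-(2,6-dihydroxy-4-(2,4,6-trihydroxyphenoxy)phenoxy)-2,6-dihydroxyphenoxy]-2,6-dihydroxyphenoxy}benzene-1,2,3-triol (CNP0308003.0)
Conditions: BBr3 (20 equiv), CH2Cl2, −78 °C to rt; then MeOH and H2O at 0 °C, Ar, degassed solvents
Reagents that add atoms: none
Why: Lewis acid ether cleavage with BBr3 removes each methyl group by bromide SN2 attack on the boron-complexed ether, while the diaryl ether oxygens, which carry no sp3 carbon, are not cleaved.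

**Compound list**
1 | 4-bromo-2,6-dimethoxyphenol | COc1cc(Br)cc(OC)c1O | starting material
2 | 2-(benzyloxy)-5-bromo-1,3-dimethoxybenzene | COc1cc(Br)cc(OC)c1OCc1ccccc1 | intermediate
3 | 2,4,6-trimethoxyphenol | COc1cc(OC)c(O)c(OC)c1 | starting material
4 | 2-(benzyloxy)-1,3-dimethoxy-5-(2,4,6-trimethoxyphenoxy)benzene | COc1cc(OC)c(Oc2cc(OC)c(OCc3ccccc3)c(OC)c2)c(OC)c1 | intermediate
5 | 2,6-dimethoxy-4-(2,4,6-trimethoxyphenoxy)phenol | COc1cc(OC)c(Oc2cc(OC)c(O)c(OC)c2)c(OC)c1 | intermediate
6 | 2-(benzyloxy)-5-[2,6-dimethoxy-4-(2,4,6-trimethoxyphenoxy)phenoxy]-1,3-dimethoxybenzene | COc1cc(OC)c(Oc2cc(OC)c(Oc3cc(OC)c(OCc4ccccc4)c(OC)c3)c(OC)c2)c(OC)c1 | intermediate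
7 | 4-[2,6-dimethoxy-4-(2,4,6-trimethoxyphenoxy)phenoxy]-2,6-dimethoxyphenol | COc1cc(OC)c(Oc2cc(OC)c(Oc3cc(OC)c(O)c(OC)c3)c(OC)c2)c(OC)c1 | intermediate
8 | trichloroethylene | ClC=C(Cl)Cl | starting material
9 | dichloroacetylene | ClC#CCl | intermediate
10 | 2-{[(E)-1,2-dichloroethenyl]oxy}-5-[2,6-dimethoxy-4-(2,4,6-trimethoxyphenoxy)phenoxy]-1,3-dimethoxybenzene | COc1cc(OC)c(Oc2cc(OC)c(Oc3cc(OC)c(O/C(Cl)=C\Cl)c(OC)c3)c(OC)c2)c(OC)c1 | intermediate
11 | 2-[(chloroethynyl)oxy]-5-[2,6-dimethoxy-4-(2,4,6-trimethoxyphenoxy)phenoxy]-1,3-dimethoxybenzene | COc1cc(OC)c(Oc2cc(OC)c(Oc3cc(OC)c(OC#CCl)c(OC)c3)c(OC)c2)c(OC)c1 | intermediate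
12 | lithium 2-{4-[2,6-dimethoxy-4-(2,4,6-trimethoxyphenoxy)phenoxy]-2,6-dimethoxyphenoxy}ethynide | COc1cc(OC)c(Oc2cc(OC)c(Oc3cc(OC)c(OC#C[Li])c(OC)c3)c(OC)c2)c(OC)c1 | intermediate
13 | benzyl 3-{4-[2,6-dimethoxy-4-(2,4,6-trimethoxyphenoxy)phenoxy]-2,6-dimethoxyphenoxy}prop-2-ynoate | COc1cc(OC)c(Oc2cc(OC)c(Oc3cc(OC)c(OC#CC(=O)OCc4ccccc4)c(OC)c3)c(OC)c2)c(OC)c1 | intermediate
14 | cyclohexane-1,3-dione | O=C1CCCC(=O)C1 | starting material
15 | 2-diazocyclohexane-1,3-dione | O=C1CCCC(=O)C1=[N+]=[N-] | intermediate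
16 | 3,4,5-trimethoxyphenol | COc1cc(O)cc(OC)c1OC | starting material
17 | 3-hydroxy-2-(3,4,5-trimethoxyphenoxy)cyclohex-2-en-1-one (enol of 2-(3,4,5-trimethoxyphenoxy)cyclohexane-1,3-dione) | COc1cc(OC2=C(O)CCCC2=O)cc(OC)c1OC | intermediate
18 | 2-(3,4,5-trimethoxyphenoxy)-3-(trimethylsilyloxy)cyclohex-2-en-1-one | COc1cc(OC2=C(O[Si](C)(C)C)CCCC2=O)cc(OC)c1OC | intermediate
19 | 2-(3,4,5-trimethoxyphenoxy)-1,3-bis(trimethylsilyloxy)cyclohexa-1,3-diene | C[Si](C)(C)OC1=CCCC(O[Si](C)(C)C)=C1Oc1cc(OC)c(OC)c(OC)c1 | intermediate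
20 | benzyl 3-{4-[2,6-dimethoxy-4-(2,4,6-trimethoxyphenoxy)phenoxy]-2,6-dimethoxyphenoxy}-6-(3,4,5-trimethoxyphenoxy)-1,5-bis(trimethylsilyloxy)bicyclo[2.2.2]octa-2,5-diene-2-carboxylate (racemic) | C[Si](C)(C)OC12CCC(C(O[Si](C)(C)C)=C1Oc1cc(OC)c(OC)c(OC)c1)C(Oc1c(OC)cc(Oc3c(OC)cc(Oc4c(OC)cc(OC)cc4OC)cc3OC)cc1OC)=C2C(=O)OCc1ccccc1 | intermediate
21 | benzyl 6-{4-[2,6-dimethoxy-4-(2,4,6-trimethoxyphenoxy)phenoxy]-2,6-dimethoxyphenoxy}-3-(3,4,5-trimethoxyphenoxy)-2,4-bis(trimethylsilyloxy)benzoate | COc1cc(OC)c(Oc2cc(OC)c(Oc3cc(OC)c(Oc4c(C(=O)OCc6ccccc6)c(O[Si](C)(C)C)c(Oc5cc(OC)c(OC)c(OC)c5)c(O[Si](C)(C)C)c4)c(OC)c3)c(OC)c2)c(OC)c1 | intermediate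
22 | benzyl 6-{4-[2,6-dimethoxy-4-(2,4,6-trimethoxyphenoxy)phenoxy]-2,6-dimethoxyphenoxy}-2,4-dihydroxy-3-(3,4,5-trimethoxyphenoxy)benzoate | COc1cc(OC)c(Oc2cc(OC)c(Oc3cc(OC)c(Oc4c(C(=O)OCc6ccccc6)c(O)c(Oc5cc(OC)c(OC)c(OC)c5)c(O)c4)c(OC)c3)c(OC)c2)c(OC)c1 | intermediate
23 | 6-{4-[2,6-dimethoxy-4-(2,4,6-trimethoxyphenoxy)phenoxy]-2,6-dimethoxyphenoxy}-2,4-dihydroxy-3-(3,4,5-trimethoxyphenoxy)benzoic acid | COc1cc(OC)c(Oc2cc(OC)c(Oc3cc(OC)c(Oc4c(C(=O)O)c(O)c(Oc5cc(OC)c(OC)c(OC)c5)c(O)c4)c(OC)c3)c(OC)c2)c(OC)c1 | intermediate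
24 | 5-{4-[2,6-dimethoxy-4-(2,4,6-trimethoxyphenoxy)phenoxy]-2,6-dimethoxyphenoxy}-2-(3,4,5-trimethoxyphenoxy)benzene-1,3-diol | COc1cc(OC)c(Oc2cc(OC)c(Oc3cc(OC)c(Oc4cc(O)c(Oc5cc(OC)c(OC)c(OC)c5)c(O)c4)c(OC)c3)c(OC)c2)c(OC)c1 | intermediate
25 | 5-{4-[4-(2,6-dihydroxy-4-(2,4,6-trihydroxyphenoxy)phenoxy)-2,6-dihydroxyphenoxy]-2,6-dihydroxyphenoxy}benzene-1,2,3-triol | Oc1cc(O)c(Oc2cc(O)c(Oc3cc(O)c(Oc4cc(O)c(Oc5cc(O)c(O)c(O)c5)c(O)c4)c(O)c3)c(O)c2)c(O)c1 | target

**Step count and risks**
Total step count: 13. Longest linear sequence: 10 steps (1, 2, 3, 4, 5, 6, 7, 11, 12, 13) from 1; the diene branch (steps 8, 9, 10) joins at step 11.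

Steps most likely to fail:

1. Step 11. The aryloxy donor may raise the LUMO of the triple bond so far that cycloaddition is slower than thermal desilylation or hydrogen shifts in 19 and oligomerisation of 13, or the ethylene extrusion may stall at the temperature the substrates tolerate. The fallback assembles ring D by known copper chemistry and sets out from phenol 7. Coupling of 7 with bromide 2 under the step 4 conditions should give the tetramer benzyl ether 2-(benzyloxy)-5-{4-[2,6-dimethoxy-4-(2,4,6-trimethoxyphenoxy)phenoxy]-2,6-dimethoxyphenoxy}-1,3-dimethoxybenzene F1. Hydrogenolysis (H2, Pd/C) should give the tetramer phenol F2. A third Ullmann-type coupling with purchased 5-bromo-1,2,3-trimethoxybenzene should give the dodecamethyl ether of the target F3. Treatment of F3 with BBr3 as in step 13 comes back to the route at 25.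

2. Step 9. The electrophilic carbenoid may alkylate the very electron-rich ring carbons of 16 instead of inserting into the O–H bond, or the diazo compound may dimerise. The fallback sets out from 16. Williamson alkylation with methyl 6-bromo-5-oxohexanoate (K2CO3, acetone, reflux) should give methyl 5-oxo-6-(3,4,5-trimethoxyphenoxy)hexanoate F4. KOtBu in THF should then close the ring by intramolecular Claisen (Dieckmann-type) acylation of the aryloxymethyl ketone enolate onto the ester, and acidification with dilute HCl brings the sequence back at 17.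

3. Step 4 (the same concern applies to step 2). The coupling of a di-ortho-substituted, easily oxidised phenoxide with an electron-rich bromide may be slow at copper, so that hydrodebromination of 2 and oxidative loss of the phenol take over. The fallback sets out from 2. Bromine–lithium exchange (n-BuLi, THF, −78 °C), B(OiPr)3 and work-up with dilute HCl should give [4-(benzyloxy)-3,5-dimethoxyphenyl]boronic acid F5. Chan–Lam coupling of F5 with phenol 5 (Cu(OAc)2, pyridine, 4 Å sieves, CH2Cl2, air as terminal oxidant, rt) forms the same C–O bond oxidatively at room temperature and comes back at 6.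

**Further compounds**
F1 | step 11 | 2-(benzyloxy)-5-{4-[2,6-dimethoxy-4-(2,4,6-trimethoxyphenoxy)phenoxy]-2,6-dimethoxyphenoxy}-1,3-dimethoxybenzene | COc1cc(OC)c(Oc2cc(OC)c(Oc3cc(OC)c(Oc4cc(OC)c(OCc5ccccc5)c(OC)c4)c(OC)c3)c(OC)c2)c(OC)c1
F2 | step 11 | 4-{4-[2,6-dimethoxy-4-(2,4,6-trimethoxyphenoxy)phenoxy]-2,6-dimethoxyphenoxy}-2,6-dimethoxyphenol | COc1cc(OC)c(Oc2cc(OC)c(Oc3cc(OC)c(Oc4cc(OC)c(O)c(OC)c4)c(OC)c3)c(OC)c2)c(OC)c1
F3 | step 11 | 5-{4-[4-(2,6-dimethoxy-4-(2,4,6-trimethoxyphenoxy)phenoxy)-2,6-dimethoxyphenoxy]-2,6-dimethoxyphenoxy}-1,2,3-trimethoxybenzene | COc1cc(OC)c(Oc2cc(OC)c(Oc3cc(OC)c(Oc4cc(OC)c(Oc5cc(OC)c(OC)c(OC)c5)c(OC)c4)c(OC)c3)c(OC)c2)c(OC)c1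
F4 | step 9 | methyl 5-oxo-6-(3,4,5-trimethoxyphenoxy)hexanoate | COC(=O)CCCC(=O)COc1cc(OC)c(OC)c(OC)c1
F5 | step 4 | [4-(benzyloxy)-3,5-dimethoxyphenyl]boronic acid | COc1cc(B(O)O)cc(OC)c1OCc1ccccc1
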